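**Plan**

- Numbering: ring A is the halogenated ring (C1 to C6). Ring B is the prenylated resorcinol ring, with C1' on the ketone carbon, C2' bearing CHO, C3' and C5' bearing OH, C4' bearing H and C6' bearing the prenyl group.
- Retrosynthesis: the three phenol protecting groups are removed and the ketone and aldehyde are taken back to a carbinol and a methyl ester. Ring B is then cut at C1'–C6' and C2'–C3'. This is possible because its oxygens sit at C3' and C5' with hydrogen at C4', while C6', C1' and C2' carry carbon substituents, which is the imprint of a 1,3-dioxygenated diene on a two-carbon alkyne.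
- Further cuts: the carbinol–alkyne bond (ring A aldehyde plus methyl propiolate) and the CH2–CH2 bond of the diene side chain (methyl acetoacetate plus prenyl bromide).
- Forward: 3-methoxy-5-methylphenol is brominated, chlorinated, formylated and protected. The propiolate acetylide installs the future diaryl carbon, and ring B is grown around it by Diels–Alder reaction and aromatisation. Reduction, double oxidation and deprotection finish the synthesis.
- Stereochemistry: the target has no stereocentre and no stereogenic alkene. The carbinol carbon is racemic throughout and ends as the ketone.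

Key step: step 10

Remark: Ar stands for 3-bromo-5-chloro-6-methoxy-2-(methoxymethoxy)-4-methylphenyl (ring A with its phenol protected as the methoxymethyl, MOM, ether). The C1=C2 geometry of diene 17 is left open because C1 ends as an aromatic carbon.

**Route**

Step 1
Reactants: 1 3-methoxy-5-methylphenol
Product: 2 2-bromo-5-methoxy-3-methylphenol
Conditions: N-bromosuccinimide (1.0 equiv, added slowly), i-Pr2NH (0.1 equiv), CH2Cl2, 0 °C
Reagents that add atoms: N-bromosuccinimide (O=C1CCC(=O)N1Br)
Why: Amine-catalysed electrophilic aromatic bromination delivers bromine ortho to the phenol through a hydrogen-bonded N-bromoamine, and of the two ortho carbons the one para to the methoxy group is the more electron-rich and less crowded, so the carbon between the two oxygens should be spared.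

Step 2
Reactants: 2 2-bromo-5-methoxy-3-methylphenol
Product: 3 2-bromo-4-chloro-5-methoxy-3-methylphenol
Conditions: SO2Cl2 (1.05 equiv), CH2Cl2, 0 °C
Reagents that add atoms: sulfuryl chloride (O=S(=O)(Cl)Cl)
Why: Electrophilic aromatic chlorination should go to the carbon para to the free hydroxyl and ortho to the methoxy group, because the only other open carbon lies between the two oxygen substituents where substitution is slowest.

Step 3
Reactants: 3 2-bromo-4-chloro-5-methoxy-3-methylphenol
Product: 5 3-bromo-5-chloro-2-hydroxy-6-methoxy-4-methylbenzaldehyde, via hydroxymethyl phenol 4 (not isolated)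
Conditions: MgCl2, Et3N, (CH2O)n, MeCN, 80 °C; then 1 M aq. HCl
Reagents that add atoms: paraformaldehyde, reacting as formaldehyde (C=O)
Why: The magnesium-phenoxide-directed ortho-formylation (Casnati–Skattebøl reaction) can only reach the single remaining ring carbon, where hydroxymethylation gives 4 and a second formaldehyde oxidises it by hydride transfer inside the magnesium chelate.

Step 4
Reactants: 5 3-bromo-5-chloro-2-hydroxy-6-methoxy-4-methylbenzaldehyde
Product: 6 3-bromo-5-chloro-6-methoxy-2-(methoxymethoxy)-4-methylbenzaldehyde (ArCHO)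
Conditions: MOMCl, i-Pr2NEt, CH2Cl2, 0 → 40 °C
Reagents that add atoms: chloromethyl methyl ether (COCCl)
Why: O-Alkylation of the acidic chelated phenol with the reactive α-chloro ether gives an acetal ether that should withstand the amide base, hydride, fluoride and oxidation steps and is removed by acid at the end.

Step 5
Reactants: 6 3-bromo-5-chloro-6-methoxy-2-(methoxymethoxy)-4-methylbenzaldehyde; 7 methyl propiolate
Product: 9 methyl 4-Ar-4-hydroxybut-2-ynoate (racemic), via lithium acetylide 8 (not isolated)
Conditions: 7, LiN(SiMe3)2, THF, −78 °C; then 6, −78 °C; AcOH quench at −78 °C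
Reagents that add atoms: none
Why: This is a 1,2-addition of a lithium acetylide to an aldehyde in which the amide base deprotonates the propiolate without touching the aryl bromide, the slim linear nucleophile tolerates both ortho substituents, and the new carbinol centre forms as a racemate that is oxidised away later.

Step 6
Reactants: 9 methyl 4-Ar-4-hydroxybut-2-ynoate
Product: 10 methyl 4-Ar-4-(tert-butyldimethylsilyloxy)but-2-ynoate (racemic)
Conditions: t-BuMe2SiOTf, 2,6-lutidine, CH2Cl2, −78 °C
Reagents that add atoms: tert-butyldimethylsilyl trifluoromethanesulfonate (CC(C)(C)[Si](C)(C)OS(=O)(=O)C(F)(F)F)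
Why: Silylation with a silyl triflate and a hindered pyridine base at low temperature should cap the crowded carbinol fast enough to avoid both the base-induced isomerisation of γ-hydroxy ynoates to γ-keto enoates and attack on the aryl MOM ether.

Step 7
Reactants: 11 methyl acetoacetate; 12 prenyl bromide (1-bromo-3-methylbut-2-ene)
Product: 14 methyl 7-methyl-3-oxooct-6-enoate, via acetoacetate dianion 13 (not isolated)
Conditions: NaH, THF, 0 °C; n-BuLi, 0 °C; then 12, 0 → 23 °C; aq. HCl
Reagents that add atoms: none
Why: In this γ-alkylation of a β-keto ester dianion the terminal carbanion is the more basic and nucleophilic site and displaces the allylic bromide by SN2 substitution.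

Step 8
Reactants: 14 methyl 7-methyl-3-oxooct-6-enoate
Product: 15 methyl 7-methyl-3-(trimethylsilyloxy)octa-2,6-dienoate (C2=C3 geometry not defined)
Conditions: Me3SiCl, Et3N, hexane, 23 °C; filtration
Reagents that add atoms: chlorotrimethylsilane (C[Si](C)(C)Cl)
Why: O-Silylation of the readily enolised β-keto ester with a chlorosilane and a tertiary amine gives the β-silyloxy enoate.

Step 9
Reactants: 15 methyl 7-methyl-3-(trimethylsilyloxy)octa-2,6-dienoate
Product: 17 (3Z)-1-methoxy-7-methyl-1,3-bis(trimethylsilyloxy)octa-1,3,6-triene, via lithium dienolate 16 (not isolated)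
Conditions: LiN(i-Pr)2, THF, −78 °C; Me3SiCl, −78 → 0 °C; salts removed under argon, used crude
Reagents that add atoms: chlorotrimethylsilane (C[Si](C)(C)Cl)
Why: γ-Deprotonation of the β-silyloxy enoate by a lithium amide followed by O-silylation of the extended enolate gives the ketene silyl acetal diene, the inner double bond taking the Z geometry of the dienolate.

Step 10
Reactants: 10 methyl 4-Ar-4-(tert-butyldimethylsilyloxy)but-2-ynoate; 17 (3Z)-1-methoxy-7-methyl-1,3-bis(trimethylsilyloxy)octa-1,3,6-triene
Product: 19 methyl 2-[Ar(tert-butyldimethylsilyloxy)methyl]-4,6-dihydroxy-3-(3-methylbut-2-enyl)benzoate (racemic), via cyclohexadiene cycloadduct 18 (not isolated)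
Conditions: 17 (3 equiv), toluene (concentrated), 110 °C, sealed tube; then 1 M aq. HCl, THF, 0 °C, brief
Reagents that add atoms: none
Why: Diene 17 and acetylenic ester 10 should combine in a thermal, asynchronous, normal-electron-demand [4+2] cycloaddition led by the nucleophilic diene terminus C4 (the carbon bearing the prenyl CH2) attacking the alkyne carbon β to the ester, while the ketene acetal carbon C1 closes onto the α carbon; the closest known reaction is the Diels–Alder benzannulation of 1-alkoxy-1,3-bis(silyloxy)dienes with acetylenic esters to give resorcylates. Ring B is closed intermolecularly, both of its new bonds (C1'–C6' and C2'–C3') arising in the one cycloaddition and not by cyclisation of a preformed chain, and the 1,4-cyclohexadiene 18 aromatises on acidic work-up by collapse of the silyl methyl ketal with loss of methanol, enolisation and cleavage of the two O–SiMe3 bonds. No lasting stereocentre is made, since the two sp3 ring carbons of 18 become aromatic and the carbinol carbon, already racemic, is not touched. The step needs regioselectivity (ester beside the new C3' hydroxyl, carbinol carbon beside the prenyl-bearing carbon), and this is secured by holding the diaryl carbon at the alcohol oxidation level so that the ester is the only acceptor polarising the triple bond and its β carbon the only electrophilic site offered to C4. Formation of the free phenol at C3' and not its methyl ether follows from the hydrolytic work-up, which turns the mixed ketal carbon into a carbonyl before enolisation.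

Step 11
Reactants: 19 methyl 2-[Ar(tert-butyldimethylsilyloxy)methyl]-4,6-dihydroxy-3-(3-methylbut-2-enyl)benzoate
Product: 20 methyl 2-[Ar(tert-butyldimethylsilyloxy)methyl]-4,6-bis(methoxymethoxy)-3-(3-methylbut-2-enyl)benzoate (racemic)
Conditions: NaH (3 equiv), MOMCl (3 equiv), DMF, 0 → 23 °C
Reagents that add atoms: chloromethyl methyl ether (COCCl)
Why: O-Alkylation of the bis-phenoxide, with the sodium salt chosen because the hydroxyl next to the ester is chelated, caps both phenols so that they neither consume hydride nor form quinone methides in the reduction and oxidation steps.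

Step 12
Reactants: 20 methyl 2-[Ar(tert-butyldimethylsilyloxy)methyl]-4,6-bis(methoxymethoxy)-3-(3-methylbut-2-enyl)benzoate
Product: 21 [2-[Ar(tert-butyldimethylsilyloxy)methyl]-4,6-bis(methoxymethoxy)-3-(3-methylbut-2-enyl)phenyl]methanol (racemic)
Conditions: i-Bu2AlH (4 equiv), CH2Cl2, −78 → 0 °C; aq. KNaC4H4O6
Reagents that add atoms: none
Why: Aluminium hydride reduction of the benzoate to the benzylic alcohol should leave the aryl halides, the acetal ethers, the silyl ether and the trisubstituted alkene untouched.

Step 13
Reactants: 21 [2-[Ar(tert-butyldimethylsilyloxy)methyl]-4,6-bis(methoxymethoxy)-3-(3-methylbut-2-enyl)phenyl]methanol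
Product: 22 [2-[Ar(hydroxy)methyl]-4,6-bis(methoxymethoxy)-3-(3-methylbut-2-enyl)phenyl]methanol (racemic diol)
Conditions: Bu4NF, THF, 0 → 40 °C
Reagents that add atoms: none
Why: Fluoride-induced Si–O cleavage frees the diaryl carbinol, and a silyl shift to the primary oxygen beforehand would be harmless because both hydroxyls are wanted free.

Step 14
Reactants: 22 [2-[Ar(hydroxy)methyl]-4,6-bis(methoxymethoxy)-3-(3-methylbut-2-enyl)phenyl]methanol
Product: 23 2-[3-bromo-5-chloro-6-methoxy-2-(methoxymethoxy)-4-methylbenzoyl]-4,6-bis(methoxymethoxy)-3-(3-methylbut-2-enyl)benzaldehyde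
Conditions: (COCl)2 (4 equiv), DMSO (8 equiv), CH2Cl2, −78 °C; then Et3N, −78 → 0 °C
Reagents that add atoms: none
Why: The Swern oxidation activates both hydroxyls as alkoxysulfonium ions before any carbonyl exists, so the base then converts them together into ketone and aldehyde without passing through a hydroxy aldehyde that would close to a lactol and be over-oxidised to the phthalide.

Step 15
Reactants: 23 2-[3-bromo-5-chloro-6-methoxy-2-(methoxymethoxy)-4-methylbenzoyl]-4,6-bis(methoxymethoxy)-3-(3-methylbut-2-enyl)benzaldehyde
Product: 24 Pestalone G, 2-(3-bromo-5-chloro-2-hydroxy-6-methoxy-4-methylbenzoyl)-4,6-dihydroxy-3-(3-methylbut-2-enyl)benzaldehyde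
Conditions: 3 M aq. HCl, THF, 23 → 40 °C
Reagents that add atoms: none
Why: Acid-catalysed hydrolysis of the three aryl methoxymethyl acetals, eased by the neighbouring carbonyl groups, is run dilute and at or below 40 °C so that the prenyl alkene is not protonated and no chroman forms with the adjacent phenol.

**Compound list** (Ar = 3-bromo-5-chloro-6-methoxy-2-(methoxymethoxy)-4-methylphenyl)

1 | 3-methoxy-5-methylphenol | COc1cc(C)cc(O)c1 | starting material
2 | 2-bromo-5-methoxy-3-methylphenol | Oc1cc(OC)cc(C)c1Br | intermediate
3 | 2-bromo-4-chloro-5-methoxy-3-methylphenol | Oc1cc(OC)c(Cl)c(C)c1Br | intermediate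
4 | 2-bromo-4-chloro-6-(hydroxymethyl)-5-methoxy-3-methylphenol (formed in the flask as its magnesium salt, not isolated) | Oc1c(CO)c(OC)c(Cl)c(C)c1Br | intermediate
5 | 3-bromo-5-chloro-2-hydroxy-6-methoxy-4-methylbenzaldehyde | O=Cc1c(OC)c(Cl)c(C)c(Br)c1O | intermediate
6 | 3-bromo-5-chloro-6-methoxy-2-(methoxymethoxy)-4-methylbenzaldehyde | O=Cc1c(OC)c(Cl)c(C)c(Br)c1OCOC | intermediate
7 | methyl propiolate | C#CC(=O)OC | starting material
8 | methyl 3-lithiopropiolate (formed in the flask, not isolated) | [Li]C#CC(=O)OC | intermediate
9 | methyl 4-Ar-4-hydroxybut-2-ynoate (racemic) | COC(=O)C#CC(O)c1c(OC)c(Cl)c(C)c(Br)c1OCOC | intermediate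
10 | methyl 4-Ar-4-(tert-butyldimethylsilyloxy)but-2-ynoate (racemic) | COC(=O)C#CC(O[Si](C)(C)C(C)(C)C)c1c(OC)c(Cl)c(C)c(Br)c1OCOC | intermediate
11 | methyl acetoacetate | CC(=O)CC(=O)OC | starting material
12 | prenyl bromide | CC(C)=CCBr | starting material
13 | sodium lithium dianion of methyl acetoacetate (formed in the flask, not isolated) | C=C([O-])C=C([O-])OC.[Na+].[Li+] | intermediate
14 | methyl 7-methyl-3-oxooct-6-enoate | COC(=O)CC(=O)CCC=C(C)C | intermediate
15 | methyl 7-methyl-3-(trimethylsilyloxy)octa-2,6-dienoate (C2=C3 geometry not defined) | COC(=O)C=C(O[Si](C)(C)C)CCC=C(C)C | intermediate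
16 | lithium (3Z)-1-methoxy-7-methyl-3-(trimethylsilyloxy)octa-1,3,6-trien-1-olate (formed in the flask, not isolated) | COC([O-])=C/C(O[Si](C)(C)C)=C/CC=C(C)C.[Li+] | intermediate
17 | (3Z)-1-methoxy-7-methyl-1,3-bis(trimethylsilyloxy)octa-1,3,6-triene | COC(O[Si](C)(C)C)=C/C(O[Si](C)(C)C)=C/CC=C(C)C | intermediate
18 | methyl 2-[Ar(tert-butyldimethylsilyloxy)methyl]-6-methoxy-3-(3-methylbut-2-enyl)-4,6-bis(trimethylsilyloxy)cyclohexa-1,4-diene-1-carboxylate (mixture of diastereomers, formed in the flask, not isolated) | COC(=O)C1=C(C(O[Si](C)(C)C(C)(C)C)c2c(OC)c(Cl)c(C)c(Br)c2OCOC)C(CC=C(C)C)C(O[Si](C)(C)C)=CC1(OC)O[Si](C)(C)C | intermediate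
19 | methyl 2-[Ar(tert-butyldimethylsilyloxy)methyl]-4,6-dihydroxy-3-(3-methylbut-2-enyl)benzoate (racemic) | COC(=O)c1c(O)cc(O)c(CC=C(C)C)c1C(O[Si](C)(C)C(C)(C)C)c1c(OC)c(Cl)c(C)c(Br)c1OCOC | intermediate
20 | methyl 2-[Ar(tert-butyldimethylsilyloxy)methyl]-4,6-bis(methoxymethoxy)-3-(3-methylbut-2-enyl)benzoate (racemic) | COC(=O)c1c(OCOC)cc(OCOC)c(CC=C(C)C)c1C(O[Si](C)(C)C(C)(C)C)c1c(OC)c(Cl)c(C)c(Br)c1OCOC | intermediate
21 | [2-[Ar(tert-butyldimethylsilyloxy)methyl]-4,6-bis(methoxymethoxy)-3-(3-methylbut-2-enyl)phenyl]methanol (racemic) | OCc1c(OCOC)cc(OCOC)c(CC=C(C)C)c1C(O[Si](C)(C)C(C)(C)C)c1c(OC)c(Cl)c(C)c(Br)c1OCOC | intermediate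
22 | [2-[Ar(hydroxy)methyl]-4,6-bis(methoxymethoxy)-3-(3-methylbut-2-enyl)phenyl]methanol (racemic) | OCc1c(OCOC)cc(OCOC)c(CC=C(C)C)c1C(O)c1c(OC)c(Cl)c(C)c(Br)c1OCOC | intermediate
23 | 2-[3-bromo-5-chloro-6-methoxy-2-(methoxymethoxy)-4-methylbenzoyl]-4,6-bis(methoxymethoxy)-3-(3-methylbut-2-enyl)benzaldehyde | O=Cc1c(OCOC)cc(OCOC)c(CC=C(C)C)c1C(=O)c1c(OC)c(Cl)c(C)c(Br)c1OCOC | intermediate
24 | Pestalone G | COc1c(Cl)c(C)c(Br)c(O)c1C(=O)c1c(C=O)c(O)cc(O)c1CC=C(C)C | target

**Step count and risks**

Total step count: 15 (ring A arm steps 1–6, diene arm steps 7–9, joined in step 10).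
Longest linear sequence: 12 steps (steps 1–6 and 10–15, from 3-methoxy-5-methylphenol).

Steps most likely to fail:

1. Step 10. The cycloaddition may be outrun by thermal decay or protodesilylation of the diene, because the alkyne is activated by one ester only and its β carbon is shielded by the silylated, doubly ortho-substituted benzylic group. The fallback sets out from alcohol 9 and diene 17 and returns at diol 22. The carbinol of 9 is capped in the flask with N,O-bis(trimethylsilyl)acetamide to give the much smaller dienophile methyl 4-Ar-4-(trimethylsilyloxy)but-2-ynoate F1, which is heated with 17 as in step 10. Work-up with 1 M HCl in THF removes all three trimethylsilyl groups, and the freed carbinol closes onto the neighbouring methyl ester to give the lactone 3-Ar-5,7-dihydroxy-4-(3-methylbut-2-enyl)isobenzofuran-1(3H)-one F2. Both phenols are etherified (MOMCl, i-Pr2NEt, Bu4NI, CH2Cl2, 40 °C) to 3-Ar-5,7-bis(methoxymethoxy)-4-(3-methylbut-2-enyl)isobenzofuran-1(3H)-one F3, and LiAlH4 in THF at 0 °C opens the lactone to diol 22, from which step 14 follows.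

2. Step 14. The crowded secondary hydroxyl may be activated more slowly than the primary one, so that the aldehyde appears while the carbinol is still free, the two close to a lactol and further oxidation gives the phthalide. The fallback sets out from 21 and returns at 23, oxidising the two carbons one after the other. Acetylation of the primary alcohol (Ac2O, pyridine, DMAP) gives [2-[Ar(tert-butyldimethylsilyloxy)methyl]-4,6-bis(methoxymethoxy)-3-(3-methylbut-2-enyl)phenyl]methyl acetate F4. Bu4NF buffered with AcOH then frees the carbinol to give [2-[Ar(hydroxy)methyl]-4,6-bis(methoxymethoxy)-3-(3-methylbut-2-enyl)phenyl]methyl acetate F5. Dess–Martin periodinane with NaHCO3 oxidises it to [2-(Ar-carbonyl)-4,6-bis(methoxymethoxy)-3-(3-methylbut-2-enyl)phenyl]methyl acetate F6. K2CO3 in MeOH at 0 °C removes the acetate to give Ar [2-(hydroxymethyl)-3,5-bis(methoxymethoxy)-6-(3-methylbut-2-enyl)phenyl] ketone F7. Its ring tautomer is a hemiketal without a carbinol hydrogen and cannot be over-oxidised, so MnO2 in CH2Cl2 should then give keto aldehyde 23.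

3. Step 1. Bromination may spread over the carbon para to the hydroxyl and the carbon between the two oxygens, so that material is lost in a separation of isomers. The fallback sets out from 1 and returns at 3, inverting the order of halogenation so that the selectivity-determining event is a para-chlorination. SO2Cl2 with catalytic Bu2S and AlCl3 (para-directing sulfide catalysis) gives 4-chloro-3-methoxy-5-methylphenol F8, in which only the two ortho carbons remain open. N-Bromosuccinimide then brominates the one para to the methoxy group to give 3, from which step 3 follows.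

**Further compounds**

F1 | step 10 | methyl 4-Ar-4-(trimethylsilyloxy)but-2-ynoate (racemic) | COC(=O)C#CC(O[Si](C)(C)C)c1c(OC)c(Cl)c(C)c(Br)c1OCOC
F2 | step 10 | 3-Ar-5,7-dihydroxy-4-(3-methylbut-2-enyl)isobenzofuran-1(3H)-one (racemic) | O=C1OC(c2c(OC)c(Cl)c(C)c(Br)c2OCOC)c2c(CC=C(C)C)c(O)cc(O)c12
F3 | step 10 | 3-Ar-5,7-bis(methoxymethoxy)-4-(3-methylbut-2-enyl)isobenzofuran-1(3H)-one (racemic) | O=C1OC(c2c(OC)c(Cl)c(C)c(Br)c2OCOC)c2c(CC=C(C)C)c(OCOC)cc(OCOC)c12
F4 | step 14 | [2-[Ar(tert-butyldimethylsilyloxy)methyl]-4,6-bis(methoxymethoxy)-3-(3-methylbut-2-enyl)phenyl]methyl acetate (racemic) | CC(=O)OCc1c(OCOC)cc(OCOC)c(CC=C(C)C)c1C(O[Si](C)(C)C(C)(C)C)c1c(OC)c(Cl)c(C)c(Br)c1OCOC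
F5 | step 14 | [2-[Ar(hydroxy)methyl]-4,6-bis(methoxymethoxy)-3-(3-methylbut-2-enyl)phenyl]methyl acetate (racemic) | CC(=O)OCc1c(OCOC)cc(OCOC)c(CC=C(C)C)c1C(O)c1c(OC)c(Cl)c(C)c(Br)c1OCOC
F6 | step 14 | [2-(Ar-carbonyl)-4,6-bis(methoxymethoxy)-3-(3-methylbut-2-enyl)phenyl]methyl acetate | CC(=O)OCc1c(OCOC)cc(OCOC)c(CC=C(C)C)c1C(=O)c1c(OC)c(Cl)c(C)c(Br)c1OCOC
F7 | step 14 | Ar [2-(hydroxymethyl)-3,5-bis(methoxymethoxy)-6-(3-methylbut-2-enyl)phenyl] ketone | OCc1c(OCOC)cc(OCOC)c(CC=C(C)C)c1C(=O)c1c(OC)c(Cl)c(C)c(Br)c1OCOC
F8 | step 1 | 4-chloro-3-methoxy-5-methylphenol | COc1cc(O)cc(C)c1Cl
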